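Ask of each given number what an error in it would do to the share of D in D plus J, before reckoning that share.

common to all: G 0.5 mol%
- dawn: Z 7.5 mM; Q 1.1 equiv; run made earlier
- summer: Z 11 mM; Q 1.1 equiv; run made earlier
- flask: Z 15 mM; Q 1.10 equiv; time 8.0 min

| run | time / min | D / % | J / % |
|---|---|---|---|
| dawn | 0.833 | 15.1 | 3.4 |
| dawn | 2.00 | 17.0 | 6.4 |
| dawn | 4.00 | 15.0 | 11.9 |
| dawn | 10.0 | 13.4 | 19.6 |
| summer | 1.33 | 19.9 | 8.5 |
| summer | 3.00 | 19.8 | 13.2 |
| summer | 6.00 | 19.0 | 20.1 |
| summer | 10.0 | 15.6 | 25.6 |

(scatter of a reading: 0.5 percentage points)

1. share of D in D plus J at 0.80 s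
2. share of D in D plus J at 8.0 min
3. which of D and J there is more of at 8.0 min



The equivalents of Q and the loading of G in the flask equal those of the dawn and summer runs, so they drop out of a comparison. The charge of Z and the time remain, perhaps as one number, the dose, charge times time. At fixed loading the charge of G follows the charge of Z, and if G is lost in pairs (second-order decay), its time integral is a logarithm of one plus a multiple of the dose. At nearly equal dose, the dawn run at 2.00 min reads a share of 72.6% and the summer run at 1.33 min reads 70.1%.

The last readings of the two runs give 0.300 for the rise of ln(J/D) per unit of ln(dose), the dose slope. The flask at 8.0 min has 1.09 times the dose of the summer run's end. With the slope at zero its share is 37.9%, and with the slope doubled it is 36.6%. An error of 0.5 percentage points in the summer run's last D moves the share by 0.75 points. The reckoned share is 37.3%, so J leads. For 0.80 s, far earlier than the first dawn reading, the first two dawn readings, taken at one charge, give a slope of 0.587 and a looser share of 97.1%.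

The forecast differs from this reckoning in both shares, with 80% at 0.80 s and 41% at 8.0 min, agrees with it in putting J ahead, and says of the early share: “It appears to fall with concentration”.

The flask gives 96.3% at 0.80 s and 39.3% at 8.0 min, with D at 18.3% and J at 28.3%.

    Z + Q ⇌ J (K = 2600 M⁻¹, k = 0.0313 M⁻¹ s⁻¹)
    Z + Q ⇌ D (K = 36.0 M⁻¹, k = 0.941 M⁻¹ s⁻¹)
    2 G → X (k = 267 M⁻¹ s⁻¹)
    D + G ⇌ J + G, rate k4*[G]*[D] forward; the back reaction follows from the equilibrium constant (k = 170 M⁻¹ s⁻¹)

The slope 0.300 on the summer run's last reading had given 37.3%, which is 2 points below the flask. The neighbour flask with 25 mM of Z, at the same equivalents, loading and time, takes the same slope on the same reading and reckons to a share of D in D plus J of 33.7%. That neighbour flask gives 35.1%.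

The earlier runs and the new flask stem from a simulated flask from invented constants, and the scatter is random.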